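**Retrosynthetic overview**
1. The two prenyl groups come from two C-allyl groups by cross-metathesis with 2-methyl-2-butene; the C-allyl groups come from a double aromatic Claisen rearrangement of bis-allyl ether 9.
2. Compound 9 comes from 2,4,6-trihydroxybenzophenone 7: allylate the para OH and one ortho OH, then methylate the last, chelated OH, which fixes OMe ortho to the C=O.
3. Compound 7 comes from triketo ester 5 by an intramolecular Claisen cyclisation and aromatisation. This is the only ring formed; the phenyl ring is bought with methyl benzoate.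
4. Compound 5 comes from the key intermolecular Claisen condensation of the trianion of methyl 3,5-dioxohexanoate 2 with methyl benzoate 3, which makes the future aryl–C(=O) bond.
5. Compound 2 comes from dehydroacetic acid 1.

Assumption: the target has no stereocentre and no stereogenic double bond, so it is one achiral compound and no stereocontrol is needed.

**Route**

Step 1
Reactants: 1 dehydroacetic acid (3-acetyl-4-hydroxy-6-methyl-2H-pyran-2-one)
Product: 2 methyl 3,5-dioxohexanoate
Conditions: Mg(OMe)2 (2.5 equiv), MeOH, reflux, 6 h; then cold 2 M HCl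
Reagents that add atoms: magnesium methoxide, C[O-].C[O-].[Mg+2] (in methanol, CO)
Why: Methoxide opens the lactone and removes the 3-acetyl group by retro-Claisen cleavage, driven by formation of the stable magnesium chelate of the β,δ-diketo ester.

Step 2
Reactants: 2 methyl 3,5-dioxohexanoate; 3 methyl benzoate
Product: 5 methyl 3,5,7-trioxo-7-phenylheptanoate, via trilithium trianion 4 (not isolated)
Conditions: 2 (2.0 equiv), commercial LDA solution (6.2 equiv), THF, 0 °C, 1 h; then 3 (1.0 equiv), 0 °C → rt; cold 2 M HCl quench; the excess of 2 absorbs the acidic proton of the product; 5 is used crude and cold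
Reagents that add atoms: none
Why: Crossed Claisen condensation in which the terminal, most nucleophilic carbanion of trianion 4 attacks the non-enolisable ester 3, forming the PhC(=O)–CH2 bond that becomes the aryl–carbonyl bond.

Step 3
Reactants: 5 methyl 3,5,7-trioxo-7-phenylheptanoate
Product: 7 2,4,6-trihydroxybenzophenone, via 2-benzoylcyclohexane-1,3,5-trione 6 (not isolated)
Conditions: degassed 1 M aq KOH (5 equiv), 0 °C → rt, Ar; then 2 M HCl to pH 2
Reagents that add atoms: none
Why: Intramolecular Claisen (Dieckmann-type) acylation of the C6 carbanion by the ester closes the ring as trione 6, which aromatises irreversibly by enolisation; strong aqueous base favours this over the reversible aldol closure onto the phenyl ketone.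

Step 4
Reactants: 7 2,4,6-trihydroxybenzophenone
Product: 8 4,6-bis(allyloxy)-2-hydroxybenzophenone
Conditions: allyl bromide (2.1 equiv), K2CO3 (2.2 equiv), acetone, reflux
Reagents that add atoms: allyl bromide, C=CCBr
Why: Williamson etherification takes the free para OH and then one of the two equivalent ortho OH groups, and stops there because the last OH is strongly hydrogen-bonded to the carbonyl.

Step 5
Reactants: 8 4,6-bis(allyloxy)-2-hydroxybenzophenone
Product: 9 4,6-bis(allyloxy)-2-methoxybenzophenone
Conditions: MeI (3 equiv), K2CO3 (3 equiv), DMF, 50 °C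
Reagents that add atoms: iodomethane, CI
Why: Forcing Williamson methylation of the only remaining (chelated) phenol places the methoxy group ortho to the carbonyl by construction.

Step 6
Reactants: 9 4,6-bis(allyloxy)-2-methoxybenzophenone
Product: 11 3,5-diallyl-2,4-dihydroxy-6-methoxybenzophenone, via mono-Claisen phenol 10 (not isolated)
Conditions: PhNEt2, 200 °C, Ar, sealed tube, 4–6 h
Reagents that add atoms: none
Why: Two consecutive aromatic Claisen [3,3] rearrangements (ortho, or ortho then Cope to para if the ortho site is taken) must deliver both unsubstituted allyl groups to C3 and C5, the only free ring positions, whichever ether moves first (10 shows the ether ortho to the benzoyl moving first).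

Step 7
Reactants: 11 3,5-diallyl-2,4-dihydroxy-6-methoxybenzophenone
Product: 12 (2,4-dihydroxy-6-methoxy-3,5-bis(3-methylbut-2-en-1-yl)phenyl)(phenyl)methanone
Conditions: Grubbs II (2 × 5 mol%), 2-methyl-2-butene/CH2Cl2 (1:1), 40 °C, sealed tube, 12 h
Reagents that add atoms: 2-methyl-2-butene, CC=C(C)C
Why: Olefin cross-metathesis of each terminal allyl group with a large excess of 2-methyl-2-butene gives the trisubstituted prenyl alkene, tolerates free phenols and the ketone, and creates no stereochemical issue.

**Compound list**
1 | dehydroacetic acid (3-acetyl-4-hydroxy-6-methyl-2H-pyran-2-one) | CC(=O)C1=C(O)C=C(C)OC1=O | starting material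
2 | methyl 3,5-dioxohexanoate | CC(=O)CC(=O)CC(=O)OC | intermediate
3 | methyl benzoate | COC(=O)c1ccccc1 | starting material
4 | trilithium trianion (tris-enolate) of methyl 3,5-dioxohexanoate | [Li+].[Li+].[Li+].C=C([O-])C=C([O-])C=C([O-])OC | intermediate (not isolated)
5 | methyl 3,5,7-trioxo-7-phenylheptanoate | COC(=O)CC(=O)CC(=O)CC(=O)c1ccccc1 | intermediate
6 | 2-benzoylcyclohexane-1,3,5-trione | O=C1CC(=O)C(C(=O)c2ccccc2)C(=O)C1 | intermediate (not isolated)
7 | 2,4,6-trihydroxybenzophenone | O=C(c1ccccc1)c1c(O)cc(O)cc1O | intermediate
8 | 4,6-bis(allyloxy)-2-hydroxybenzophenone | O=C(c1ccccc1)c1c(O)cc(OCC=C)cc1OCC=C | intermediate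
9 | 4,6-bis(allyloxy)-2-methoxybenzophenone | COc1cc(OCC=C)cc(OCC=C)c1C(=O)c1ccccc1 | intermediate
10 | 3-allyl-4-(allyloxy)-2-hydroxy-6-methoxybenzophenone | COc1cc(OCC=C)c(CC=C)c(O)c1C(=O)c1ccccc1 | intermediate (not isolated)
11 | 3,5-diallyl-2,4-dihydroxy-6-methoxybenzophenone | COc1c(CC=C)c(O)c(CC=C)c(O)c1C(=O)c1ccccc1 | intermediate
12 | (2,4-dihydroxy-6-methoxy-3,5-bis(3-methylbut-2-en-1-yl)phenyl)(phenyl)methanone | COc1c(CC=C(C)C)c(O)c(CC=C(C)C)c(O)c1C(=O)c1ccccc1 | target

**Summary**
Total step count: 7. Longest linear sequence: 7 steps (1 → 12); methyl benzoate 3 enters at step 2.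

Steps most likely to fail:

Step 3 (the triketo ester can close by aldol onto the phenyl ketone to give a biphenyl resorcylate, or lactonise to a pyrone, instead of the Claisen closure). Fallback, setting out from 3 and returning at 7: saponify 3 (LiOH, THF/H2O) to benzoic acid F3, then acylate commercial phloroglucinol directly with it (ZnCl2, POCl3, 70 °C, Friedel–Crafts type) to give 7. The phloroglucinol ring is then bought instead of built.

Step 2 (acylation of a trianion; the product is acid- and base-sensitive and yields are moderate). Fallback, setting out from 3 and returning at 5: condense 3 with the dianion of pentane-2,4-dione (NaH then n-BuLi, THF, 0 °C) to give 1-phenylhexane-1,3,5-trione F1. Form its trianion (LDA, 3.2 equiv) and carboxylate with CO2 to give 3,5,7-trioxo-7-phenylheptanoic acid F2. Esterify cold with TMSCHN2 (PhMe/MeOH, 0 °C) to give 5. The chain is assembled in the opposite order, so the ester terminus is introduced last.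

Step 4 (over-allylation to the tris-ether or some C-allylation of the electron-rich ring). Fallback, setting out from 7 and returning at 9: protect with MOMCl (2.2 equiv), DIPEA, CH2Cl2, 0 °C to give 2-hydroxy-4,6-bis(methoxymethoxy)benzophenone F4. Methylate the chelated OH (MeI, K2CO3, DMF) to give 2-methoxy-4,6-bis(methoxymethoxy)benzophenone F5. Remove both MOM groups (HCl, MeOH, 50 °C) to give 2,4-dihydroxy-6-methoxybenzophenone F6. Allylate both OH groups exhaustively (excess allyl bromide, K2CO3, DMF, 60 °C) to give 9. No selective alkylation is needed on this path.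

**Further compounds**
F1 | step 2 | 1-phenylhexane-1,3,5-trione | CC(=O)CC(=O)CC(=O)c1ccccc1
F2 | step 2 | 3,5,7-trioxo-7-phenylheptanoic acid | OC(=O)CC(=O)CC(=O)CC(=O)c1ccccc1
F3 | step 3 | benzoic acid | OC(=O)c1ccccc1
F4 | step 4 | 2-hydroxy-4,6-bis(methoxymethoxy)benzophenone | COCOc1cc(O)c(C(=O)c2ccccc2)c(OCOC)c1
F5 | step 4 | 2-methoxy-4,6-bis(methoxymethoxy)benzophenone | COCOc1cc(OC)c(C(=O)c2ccccc2)c(OCOC)c1
F6 | step 4 | 2,4-dihydroxy-6-methoxybenzophenone | COc1cc(O)cc(O)c1C(=O)c1ccccc1
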